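Partner is conserved: each unit of it ends as partner, quenched reagent, catalyst intermediate C, target or isomer of the product.

    substrate + free catalyst ⇌ catalyst intermediate A (K1 = 7.8 L mol⁻¹, k1 = 14 L mol⁻¹ s⁻¹)
    catalyst intermediate A → catalyst intermediate B (k2 = 2.0 s⁻¹)
    partner + catalyst intermediate B → catalyst intermediate C (k3 = 150 L mol⁻¹ s⁻¹)
    catalyst intermediate C → free catalyst + target (k4 = 5.4 s⁻¹)
    target + free catalyst ⇌ isomer of the product + free catalyst, rate k5*[free catalyst]*[target] forward; the back reaction follows from the equilibrium constant (K5 = 0.36, k5 = 4.4 L mol⁻¹ s⁻¹)
    partner + protic impurity → quenched reagent (k6 = 0.49 L mol⁻¹ s⁻¹)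

substrate 0.050 M (fed, over 25 min); partner 0.0350 M; protic impurity 2.50 mM; free catalyst 0.10 mM; time 50 min

1. how much of the substrate has reacted by 50 min
2. how much target there is at 50 min, in percent of the substrate charged
3. how much isomer of the product there is at 50 min, in percent of the substrate charged

Reacted substrate stands as target, isomer of the product or a catalyst-bound form. This flask therefore has a conversion ceiling: c(partner) minus c(protic impurity), plus the c(catalyst) that can hold one substrate as intermediate B, per substrate charged, which is 65.2%.

Which numbers must be good? The partner charge equals 70.0% of the substrate charge, and an error in it passes straight into the ceiling. The protic impurity subtracts 5.00%. Its charge counts in full, but k6 matters less: the pseudo-first-order half-life of the impurity is 40.4 s, short against 50 min. The catalyst adds 0.200%, a small correction.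

The constants k1, K1 and k2 enter through one time constant of substrate use, with the catalyst taken as free: 22.6 min. The constants k3 and k4 give times of 0.190 s and 0.185 s, both short against it. With the feed, this reckoning reaches 80.0% by 50 min, above the ceiling. These constants need to be good enough to keep that margin.

This reckoning commits to 65.2% conversion, with target and isomer together at 65.0%. It gives no split, since the balance holds no figure for one.

The forecast gives 65.2%, 52.5% of target and 12.5% of isomer. Its grounds: “partner runs out near the end, capping conversion at about 65%”.

The flask gives 65.2%, 52.9% and 12.1%, so the forecast stands within tolerance. At 50.0 min, 0.011% of the partner remains, and 99.5% of the catalyst sits as intermediate B, the resting state. Ten times the time leaves conversion at 65.2%, against the ceiling of 65.2%. One change that a run shows to be large enough to take the isomer answer out of the forecast's range: partner at 0.0264 M moves that answer by 5 points.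

In the neighbour flask with 0.014 M of partner, the ceiling is 23.2%. That flask reaches 23.2%.

Its constants were chosen freely; the rest is arithmetic.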